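Ring A, the 2-acyloxy-3,4-dihydro-2H-pyran O7–C8–C9–C13–C5=C6, is read as the adduct of the enal O7=C6–C5=C13 and the tethered E enol isovalerate C9=C8; everything rests on this disconnection. One intramolecular oxa-Diels–Alder reaction forms C9–C13 and O7–C8, closes rings A and B, sets C8, C9 and the quaternary C13, and installs the isovaleryl acetal without a lactol stage. Its precursor is a ring C cyclopentylidene 2-vinyl enal whose formyl group is syn to C14, so the C12 tether leaves from the outer position of the oxadiene and the competing carbon diene is disfavoured. Metathesis of the C2 and C5 vinyl groups then closes ring D.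

Key step: step 13

Numbering used for atoms and rings: C1 is the quaternary carbon with CH3 and CO2CH3; C2 its CH neighbour toward the diene; C3=C4–C5=C6–O7 the dienol ether; C8 the acetal carbon; C9 the next CH; C10 and C11 the two CH2 groups; C12 the CH bonded to C1; C13 the all-carbon quaternary centre; C14 the CH2 between C13 and C2. Ring A: O7, C8, C9, C13, C5, C6. Ring B: C9, C10, C11, C12, C13. Ring C: C1, C2, C14, C13, C12. Ring D: C2, C3, C4, C5, C13, C14.

Remark: dienal 20 is deliberately the E isomer at C13=C5 (formyl syn to C14); C1 of 4 is a labile β-keto ester centre drawn trans, and the carbinol centre of 17 (drawn for attack anti to the C12 chain) disappears in step 11.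

Step 1
Reactants: 1 methyl 3-oxohept-6-enoate; 2 allyl methyl carbonate (excess)
Product: 3 methyl (6E)-8-[(methoxycarbonyl)oxy]-3-oxooct-6-enoate
Conditions: (H2IMes)(PCy3)Cl2Ru=CHPh (3 mol%), CH2Cl2, 40 °C
Reagents that add atoms: none
Why: Olefin cross-metathesis of the terminal alkene with excess allyl carbonate should give the E allylic carbonate, the β-keto ester being tolerated.

Step 2
Reactants: 3 methyl (6E)-8-[(methoxycarbonyl)oxy]-3-oxooct-6-enoate
Product: 4 methyl (1S,5S)-2-oxo-5-vinylcyclopentane-1-carboxylate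
Conditions: [Ir(cod)Cl]2 (2 mol%), (R,R,Ra)-L (4 mol%), TBD (8 mol%), THF, 25 °C; L = O,O′-(1,1′-binaphthyl-2,2′-diyl) N,N-bis(1-phenylethyl)phosphoramidite, antipode chosen to give 5S
Reagents that add atoms: none
Why: Intramolecular iridium-catalysed asymmetric allylic alkylation: the β-keto ester carbon (C1) attacks the substituted allyl terminus (C2) in a 5-exo, branched sense, the ligand sets C2, and methoxide released from the carbonate acts as the base.

Step 3
Reactants: 4 methyl (1S,5S)-2-oxo-5-vinylcyclopentane-1-carboxylate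
Product: 5 methyl (1R,5S)-1-methyl-2-oxo-5-vinylcyclopentane-1-carboxylate
Conditions: MeI, K2CO3, acetone, 20 °C
Reagents that add atoms: iodomethane, CI
Why: C-Alkylation of the β-keto ester enolate: iodomethane approaches anti to the adjacent vinyl group, so the methyl group ends up trans and the ester cis to the vinyl group at C1.

Step 4
Reactants: 5 methyl (1R,5S)-1-methyl-2-oxo-5-vinylcyclopentane-1-carboxylate
Product: 6 methyl (1R,5S)-1-methyl-2-(trifluoromethanesulfonyloxy)-5-vinylcyclopent-2-ene-1-carboxylate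
Conditions: KN(SiMe3)2, THF, −78 °C; then PhNTf2
Reagents that add atoms: N-phenylbis(trifluoromethanesulfonimide), O=S(=O)(N(c1ccccc1)S(=O)(=O)C(F)(F)F)C(F)(F)F
Why: Enol triflate formation: the ketone can enolise only toward C13 because C1 is quaternary, so O-sulfonylation gives a single regioisomer.

Step 5
Reactants: 6 methyl (1R,5S)-1-methyl-2-(trifluoromethanesulfonyloxy)-5-vinylcyclopent-2-ene-1-carboxylate; 7 but-3-en-1-ylzinc bromide
Product: 8 methyl (1R,5S)-2-(but-3-en-1-yl)-1-methyl-5-vinylcyclopent-2-ene-1-carboxylate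
Conditions: Pd(dppf)Cl2 (5 mol%), THF, 50 °C
Reagents that add atoms: none
Why: Negishi coupling of the alkenyl triflate with a primary alkylzinc reagent attaches C11 to C12, the chelating diphosphine suppressing β-hydride elimination.

Step 6
Reactants: 8 methyl (1R,5S)-2-(but-3-en-1-yl)-1-methyl-5-vinylcyclopent-2-ene-1-carboxylate
Product: 9 methyl (1S,2R,3S,5R)-1-(but-3-en-1-yl)-2-methyl-3-vinyl-6-oxabicyclo[3.1.0]hexane-2-carboxylate
Conditions: mCPBA, CH2Cl2, 0 °C
Reagents that add atoms: 3-chloroperoxybenzoic acid, OOC(=O)c1cccc(Cl)c1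
Why: Prilezhaev epoxidation: the trisubstituted C12=C13 bond should react much faster than the two monosubstituted alkenes, on the face anti to the C1 ester and the C2 vinyl group (syn to the C1 methyl).

Step 7
Reactants: 9 methyl (1S,2R,3S,5R)-1-(but-3-en-1-yl)-2-methyl-3-vinyl-6-oxabicyclo[3.1.0]hexane-2-carboxylate
Product: 10 methyl (1R,2S,5S)-2-(but-3-en-1-yl)-1-methyl-3-oxo-5-vinylcyclopentane-1-carboxylate
Conditions: BF3·OEt2 (20 mol%), CH2Cl2, −78 °C
Reagents that add atoms: none
Why: Meinwald rearrangement: the Lewis acid opens the epoxide at tertiary C12 and the C13 hydrogen migrates anti to the departing oxygen, so the carbonyl appears at C13 and the butenyl chain ends up cis to the C1 methyl; contraction to a cyclobutane is disfavoured.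

Step 8
Reactants: 10 methyl (1R,2S,5S)-2-(but-3-en-1-yl)-1-methyl-3-oxo-5-vinylcyclopentane-1-carboxylate; 11 4,4,5,5-tetramethyl-2-vinyl-1,3,2-dioxaborolane
Product: 13 potassium trifluoro{(1E)-4-[(1S,2R,3S)-2-(methoxycarbonyl)-2-methyl-5-oxo-3-vinylcyclopentyl]but-1-en-1-yl}borate, via pinacol boronate 12 (not isolated)
Conditions: (H2IMes)(PCy3)Cl2Ru=CHPh (5 mol%), CH2Cl2, 40 °C; then KHF2, MeOH–H2O, 20 °C
Reagents that add atoms: potassium hydrogen difluoride, F.[F-].[K+]
Why: Olefin cross-metathesis with the vinylboronate is E-selective and should occur at the unhindered butenyl alkene, not at the vinyl group next to the quaternary carbon; KHF2 then converts the boronate into the trifluoroborate.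

Step 9
Reactants: 13 potassium trifluoro{(1E)-4-[(1S,2R,3S)-2-(methoxycarbonyl)-2-methyl-5-oxo-3-vinylcyclopentyl]but-1-en-1-yl}borate; 14 3-methylbutanoic acid
Product: 15 methyl (1R,2S,5S)-1-methyl-2-{(3E)-4-[(3-methylbutanoyl)oxy]but-3-en-1-yl}-3-oxo-5-vinylcyclopentane-1-carboxylate
Conditions: CuBr (10 mol%), DMAP (20 mol%), 4 Å MS, O2 (1 atm), MeCN, 60 °C
Reagents that add atoms: none
Why: Copper-catalysed oxidative C–O coupling (Chan–Lam type) of an alkenyltrifluoroborate with a carboxylic acid proceeds with retention, which fixes the E geometry of C9=C8.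

Step 10
Reactants: 15 methyl (1R,2S,5S)-1-methyl-2-{(3E)-4-[(3-methylbutanoyl)oxy]but-3-en-1-yl}-3-oxo-5-vinylcyclopentane-1-carboxylate; 16 ethynylmagnesium bromide
Product: 17 methyl (1R,2S,3R,5S)-3-ethynyl-3-hydroxy-1-methyl-2-{(3E)-4-[(3-methylbutanoyl)oxy]but-3-en-1-yl}-5-vinylcyclopentane-1-carboxylate
Conditions: CeCl3, THF, −78 °C; then aq. NH4Cl
Reagents that add atoms: none
Why: 1,2-Addition of an organocerium acetylide (Imamoto conditions) to the ketone should outrun enolisation at C12 and attack on either ester.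

Step 11
Reactants: 17 methyl (1R,2S,3R,5S)-3-ethynyl-3-hydroxy-1-methyl-2-{(3E)-4-[(3-methylbutanoyl)oxy]but-3-en-1-yl}-5-vinylcyclopentane-1-carboxylate
Product: 18 methyl (1R,2S,3Z,5S)-3-(1-iodo-2-oxoethylidene)-1-methyl-2-{(3E)-4-[(3-methylbutanoyl)oxy]but-3-en-1-yl}-5-vinylcyclopentane-1-carboxylate
Conditions: NIS, Au(PPh3)NTf2 (2 mol%), MoO2(acac)2 (2 mol%), Ph3PO, CH2Cl2, 20 °C
Reagents that add atoms: N-iodosuccinimide, O=C1CCC(=O)N1I
Why: Iodo-Meyer–Schuster rearrangement: 1,3-shift of the tertiary hydroxyl to the alkyne terminus and iodination of the allenol at C5 give the α-iodoenal, expected with the formyl group syn to the smaller C14 methylene and iodine syn to C12, the usual preference for halogen cis to the larger β-substituent.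

Step 12
Reactants: 18 methyl (1R,2S,3Z,5S)-3-(1-iodo-2-oxoethylidene)-1-methyl-2-{(3E)-4-[(3-methylbutanoyl)oxy]but-3-en-1-yl}-5-vinylcyclopentane-1-carboxylate; 19 tributyl(vinyl)stannane
Product: 20 methyl (1R,2R,3E,5S)-1-methyl-2-{(3E)-4-[(3-methylbutanoyl)oxy]but-3-en-1-yl}-3-(1-oxobut-3-en-2-ylidene)-5-vinylcyclopentane-1-carboxylate
Conditions: Pd(PPh3)4 (5 mol%), CuI (10 mol%), DMF, 40 °C
Reagents that add atoms: none
Why: Stille coupling at the C5–I bond transfers vinyl with retention of the alkene geometry, so the formyl group stays syn to C14.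

Step 13
Reactants: 20 methyl (1R,2R,3E,5S)-1-methyl-2-{(3E)-4-[(3-methylbutanoyl)oxy]but-3-en-1-yl}-3-(1-oxobut-3-en-2-ylidene)-5-vinylcyclopentane-1-carboxylate
Product: 21 methyl (1S,3S,4R,5R,8R,9S)-3,12-diethenyl-4-methyl-9-[(3-methylbutanoyl)oxy]-10-oxatricyclo[6.4.0.0(1,5)]dodec-11-ene-4-carboxylate
Conditions: Eu(fod)3 [tris(6,6,7,7,8,8,8-heptafluoro-2,2-dimethyl-3,5-octanedionato)europium] (10 mol%), toluene, 90 °C
Reagents that add atoms: none
Why: Eu(fod)3 binds O7 of the s-cis heterodiene O7=C6–C5=C13 and makes it more electrophilic, and the enol ester C9=C8 adds across C13 and O7 in a single asynchronous [4+2] step in which the C9–C13 bond is further advanced than O7–C8. The closest known reaction type is the intramolecular inverse-electron-demand oxa-Diels–Alder reaction of α,β-unsaturated aldehydes with tethered enol ethers; an enol ester dienophile and a fully substituted β-carbon are the extensions. Ring B closes through the C10–C11–C12 tether in a 5-exo sense at both π systems (C8 and C5 stay outside it), and ring A is the six-membered ring of the cycloaddition itself. C13 is set by the tether, since C9 can reach only the face of C13 that carries C11 on C12 (cis B/C junction), which places C5 on the face of the C2 vinyl group; C9 follows from the cis A/B junction that the three-atom tether imposes, and C8 from suprafacial transfer of the E geometry, which puts the acyloxy group trans to C10. The step needs periselectivity for the oxadiene over the carbon diene C3=C4–C5=C13 and over 1,5-hydrogen shift, and this is secured by the E geometry at C13=C5: the tether sits on the outer position of the oxadiene but on the inner position of the carbon diene, whose C5 vinyl group is also twisted out of conjugation by C12.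

Step 14
Reactants: 21 methyl (1S,3S,4R,5R,8R,9S)-3,12-diethenyl-4-methyl-9-[(3-methylbutanoyl)oxy]-10-oxatricyclo[6.4.0.0(1,5)]dodec-11-ene-4-carboxylate
Product: 22 CNP0315847.1, the tetracyclic isovaleryl acetal with ring D closed by C3=C4
Conditions: (H2IMes)(PCy3)Cl2Ru=CHPh (10 mol%), toluene, 60 °C
Reagents that add atoms: none
Why: Ring-closing metathesis (ene–diene): the two vinyl groups are cis on ring C, the carbene formed at the C2 vinyl group closes the six-membered ring D onto the terminal alkene of the dienol ether, and the trisubstituted enol ether C5=C6 and the acyl acetal should stay untouched.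

Compound list
1 | methyl 3-oxohept-6-enoate | COC(=O)CC(=O)CCC=C | starting material
2 | allyl methyl carbonate | C=CCOC(=O)OC | starting material
3 | methyl (6E)-8-[(methoxycarbonyl)oxy]-3-oxooct-6-enoate | COC(=O)CC(=O)CC/C=C/COC(=O)OC | intermediate
4 | methyl (1S,5S)-2-oxo-5-vinylcyclopentane-1-carboxylate (trans; C1 labile) | COC(=O)[C@H]1[C@H](C=C)CCC1=O | intermediate
5 | methyl (1R,5S)-1-methyl-2-oxo-5-vinylcyclopentane-1-carboxylate | COC(=O)[C@]1(C)[C@H](C=C)CCC1=O | intermediate
6 | methyl (1R,5S)-1-methyl-2-(trifluoromethanesulfonyloxy)-5-vinylcyclopent-2-ene-1-carboxylate | COC(=O)[C@]1(C)[C@H](C=C)CC=C1OS(=O)(=O)C(F)(F)F | intermediate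
7 | but-3-en-1-ylzinc bromide | C=CCC[Zn]Br | starting material
8 | methyl (1R,5S)-2-(but-3-en-1-yl)-1-methyl-5-vinylcyclopent-2-ene-1-carboxylate | COC(=O)[C@]1(C)[C@H](C=C)CC=C1CCC=C | intermediate
9 | methyl (1S,2R,3S,5R)-1-(but-3-en-1-yl)-2-methyl-3-vinyl-6-oxabicyclo[3.1.0]hexane-2-carboxylate (epoxide cis to the C1 methyl) | COC(=O)[C@]1(C)[C@H](C=C)C[C@H]2O[C@@]12CCC=C | intermediate
10 | methyl (1R,2S,5S)-2-(but-3-en-1-yl)-1-methyl-3-oxo-5-vinylcyclopentane-1-carboxylate | COC(=O)[C@]1(C)[C@H](C=C)CC(=O)[C@H]1CCC=C | intermediate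
11 | 4,4,5,5-tetramethyl-2-vinyl-1,3,2-dioxaborolane | C=CB1OC(C)(C)C(C)(C)O1 | starting material
12 | methyl (1R,2S,5S)-1-methyl-3-oxo-2-[(3E)-4-(4,4,5,5-tetramethyl-1,3,2-dioxaborolan-2-yl)but-3-en-1-yl]-5-vinylcyclopentane-1-carboxylate (not isolated) | COC(=O)[C@]1(C)[C@H](C=C)CC(=O)[C@H]1CC/C=C/B2OC(C)(C)C(C)(C)O2 | intermediate
13 | potassium trifluoro{(1E)-4-[(1S,2R,3S)-2-(methoxycarbonyl)-2-methyl-5-oxo-3-vinylcyclopentyl]but-1-en-1-yl}borate | COC(=O)[C@]1(C)[C@H](C=C)CC(=O)[C@H]1CC/C=C/[B-](F)(F)F.[K+] | intermediate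
14 | 3-methylbutanoic acid (isovaleric acid) | CC(C)CC(O)=O | starting material
15 | methyl (1R,2S,5S)-1-methyl-2-{(3E)-4-[(3-methylbutanoyl)oxy]but-3-en-1-yl}-3-oxo-5-vinylcyclopentane-1-carboxylate | COC(=O)[C@]1(C)[C@H](C=C)CC(=O)[C@H]1CC/C=C/OC(=O)CC(C)C | intermediate
16 | ethynylmagnesium bromide | C#C[Mg]Br | starting material
17 | methyl (1R,2S,3R,5S)-3-ethynyl-3-hydroxy-1-methyl-2-{(3E)-4-[(3-methylbutanoyl)oxy]but-3-en-1-yl}-5-vinylcyclopentane-1-carboxylate | COC(=O)[C@]1(C)[C@H](C=C)C[C@](O)(C#C)[C@H]1CC/C=C/OC(=O)CC(C)C | intermediate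
18 | methyl (1R,2S,3Z,5S)-3-(1-iodo-2-oxoethylidene)-1-methyl-2-{(3E)-4-[(3-methylbutanoyl)oxy]but-3-en-1-yl}-5-vinylcyclopentane-1-carboxylate | COC(=O)[C@]1(C)[C@H](C=C)C/C(=C(\C=O)I)[C@H]1CC/C=C/OC(=O)CC(C)C | intermediate
19 | tributyl(vinyl)stannane | C=C[Sn](CCCC)(CCCC)CCCC | starting material
20 | methyl (1R,2R,3E,5S)-1-methyl-2-{(3E)-4-[(3-methylbutanoyl)oxy]but-3-en-1-yl}-3-(1-oxobut-3-en-2-ylidene)-5-vinylcyclopentane-1-carboxylate (formyl syn to C14) | COC(=O)[C@]1(C)[C@H](C=C)C/C(=C(\C=O)C=C)[C@H]1CC/C=C/OC(=O)CC(C)C | intermediate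
21 | methyl (1S,3S,4R,5R,8R,9S)-3,12-diethenyl-4-methyl-9-[(3-methylbutanoyl)oxy]-10-oxatricyclo[6.4.0.0(1,5)]dodec-11-ene-4-carboxylate (skeleton numbering: 1R,2S,8S,9R,12R,13S) | COC(=O)[C@]1(C)[C@H](C=C)C[C@@]23C(C=C)=CO[C@@H](OC(=O)CC(C)C)[C@@H]2CC[C@@H]13 | intermediate
22 | CNP0315847.1, tetracyclic isovaleryl acetal (skeleton numbering: 1R,2S,8S,9R,12R,13S; ring D closed by C3=C4) | COC(=O)[C@]1(C)[C@@H]2C=CC3=CO[C@@H](OC(=O)CC(C)C)[C@@H]4CC[C@@H]1[C@]34C2 | target

Total step count: 14. Longest linear sequence: 14 steps (from 1).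

The three steps most likely to fail:

Step 13 (key step). The enol ester is a weak dienophile, so the cycloaddition may be slower than E/Z isomerisation at C13=C5, than 1,5-hydrogen shift from C12 or C14 to O7 (which would scramble C12), or than addition to the carbon diene. Fallback: the cycloaddition would be run one stage earlier, on iodoenal 18, whose heterodiene is more electron-poor and carries no vinyl group. Heating 18 with Eu(fod)3 should give the iodo cycloadduct methyl (1S,3S,4R,5S,8R,9S)-3-ethenyl-12-iodo-4-methyl-9-[(3-methylbutanoyl)oxy]-10-oxatricyclo[6.4.0.0(1,5)]dodec-11-ene-4-carboxylate F1. Stille coupling of F1 with 19 (Pd(PPh3)4, CuI, DMF) comes back to the route at 21.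

Step 11. NIS may iodinate the enol ester double bond, the gold catalyst may trigger cyclisation of the alkyne onto the C2 vinyl group (a 1,6-enyne), and the geometry at C13=C5 may not be controlled. Fallback: from 15, buta-1,3-dien-2-ylmagnesium chloride would be added in the presence of CeCl3 to give the tertiary dienyl carbinol methyl (1R,2S,3R,5S)-3-(buta-1,3-dien-2-yl)-3-hydroxy-1-methyl-2-{(3E)-4-[(3-methylbutanoyl)oxy]but-3-en-1-yl}-5-vinylcyclopentane-1-carboxylate F2. Oxidation of F2 with pyridinium chlorochromate, C5H5NH[CrO3Cl] (oxidative 1,3-transposition of a tertiary allylic alcohol), should give dienal 20 directly, where the route is rejoined without iodine, gold or tin.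

Step 7. The C1 ester group or a ring bond may migrate instead of the C13 hydrogen, or the new ketone may enolise and scramble C12. Fallback: from 9, the epoxide would be isomerised with Et2Al(TMP) to the exocyclic allylic alcohol methyl (1R,2Z,3R,5S)-2-(but-3-en-1-ylidene)-3-hydroxy-1-methyl-5-vinylcyclopentane-1-carboxylate F3. Dess–Martin oxidation would give the alkylidene ketone methyl (1R,2Z,5S)-2-(but-3-en-1-ylidene)-1-methyl-3-oxo-5-vinylcyclopentane-1-carboxylate F4, and conjugate reduction of F4 with [(Ph3P)CuH]6 followed by protonation of the enolate comes back to the route at 10. This fallback gives no control over C12, so the C12 epimer would have to be separated and recycled by base equilibration.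

Further compounds
F1 | step 13 | methyl (1S,3S,4R,5S,8R,9S)-3-ethenyl-12-iodo-4-methyl-9-[(3-methylbutanoyl)oxy]-10-oxatricyclo[6.4.0.0(1,5)]dodec-11-ene-4-carboxylate | COC(=O)[C@]1(C)[C@H](C=C)C[C@@]23C(I)=CO[C@@H](OC(=O)CC(C)C)[C@@H]2CC[C@@H]13
F2 | step 11 | methyl (1R,2S,3R,5S)-3-(buta-1,3-dien-2-yl)-3-hydroxy-1-methyl-2-{(3E)-4-[(3-methylbutanoyl)oxy]but-3-en-1-yl}-5-vinylcyclopentane-1-carboxylate | COC(=O)[C@]1(C)[C@H](C=C)C[C@](O)(C(=C)C=C)[C@H]1CC/C=C/OC(=O)CC(C)C
F3 | step 7 | methyl (1R,2Z,3R,5S)-2-(but-3-en-1-ylidene)-3-hydroxy-1-methyl-5-vinylcyclopentane-1-carboxylate | COC(=O)[C@]1(C)[C@H](C=C)C[C@@H](O)/C1=C\CC=C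
F4 | step 7 | methyl (1R,2Z,5S)-2-(but-3-en-1-ylidene)-1-methyl-3-oxo-5-vinylcyclopentane-1-carboxylate | COC(=O)[C@]1(C)[C@H](C=C)CC(=O)/C1=C\CC=C
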